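The tertiary carbinol C5 of ring A sits next to the spiro carbon C6, and the C8=C9 position of ring B (the later Br/Cl site) lies γ,δ to C5. This is the retron of a Claisen rearrangement. The route therefore contracts a ring A-fused 2-methyl-2-vinyl-4-silyloxy-3,4-dihydro-2H-pyran (oxygen joining C5 and C9) by a [3,3] shift. In one operation this forms C6–C7, closes ring B, unmasks the C5 ketone and transfers the C9 configuration to C6. The pyran is built from an enantioenriched bromo ring A keto ester and a C9–C11 aldehyde, with C11 set by catalyst-controlled reduction of the derived dihydropyranone.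

Key step: step 12

Remark: atoms are numbered as in the target (ring A C1–C6, ring B C6–C11, C6 spiro); the antipodes of the chiral ligands in steps 1 and 4 are taken as those that deliver the 2R bromide and the 2R ether.

Step 1
Reactants: 1 3-methylbut-2-en-1-ol
Product: 2 (2R)-2-bromo-3-chloro-3-methylbutan-1-ol
Conditions: NBS, ClTi(OiPr)3, chiral tridentate Schiff-base ligand (salicylaldimine of an amino alcohol, 20 mol %), hexanes, −20 °C
Reagents that add atoms: N-bromosuccinimide, O=C1CCC(=O)N1Br; chlorotitanium triisopropoxide, CC(C)O[Ti](Cl)(OC(C)C)OC(C)C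
Why: Catalytic enantioselective bromochlorination of an allylic alcohol: the titanium-bound substrate takes up Br+ from NBS and chloride from titanium in an anti sense, chloride going to the tertiary carbon, so the chiral ligand sets the bromine-bearing centre (the later C2) as R.

Step 2
Reactants: 2 (2R)-2-bromo-3-chloro-3-methylbutan-1-ol; 3 methyl acetoacetate
Product: 5 methyl (6R)-6-bromo-7-chloro-7-methyl-3-oxooctanoate, via primary triflate 4 (not isolated)
Conditions: Tf2O, 2,6-lutidine, CH2Cl2, −78 °C; then dianion of 3 [LiN(iPr)2 (2.1 equiv), THF, 0 °C], −78 → −30 °C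
Reagents that add atoms: none
Why: Triflation followed by SN2 alkylation at the terminal, more basic carbon of the acetoacetate dianion (dianion γ-alkylation) extends the chain without touching the C–Br stereocentre.

Step 3
Reactants: 5 methyl (6R)-6-bromo-7-chloro-7-methyl-3-oxooctanoate
Product: 6 methyl (5R)-5-bromo-6,6-dimethyl-2-oxocyclohexane-1-carboxylate
Conditions: (CF3)2CHOH, 23 °C
Reagents that add atoms: none
Why: In the strongly ionising, non-nucleophilic solvent the tertiary chloride leaves with anchimeric assistance from the neighbouring bromine and the resulting bromonium ion is captured at its tertiary carbon by the enol carbon of the β-keto ester (bromonium-type cation–olefin carbocyclisation to a six-membered ring), while the bromine-bearing carbon is never opened and keeps its R configuration.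

Step 4
Reactants: 7 2-methyl-2-vinyloxirane (racemic)
Product: 8 (2R)-2-[(4-methoxybenzyl)oxy]-2-methylbut-3-en-1-ol
Conditions: 4-MeOC6H4CH2OH, Pd2(dba)3·CHCl3 (1 mol %), enantiopure N,N′-(trans-cyclohexane-1,2-diyl)bis[2-(diphenylphosphino)benzamide] (3 mol %), Et3B (1 mol %), CH2Cl2, 23 °C
Reagents that add atoms: 4-methoxybenzyl alcohol, COc1ccc(CO)cc1
Why: Palladium-catalysed dynamic kinetic asymmetric allylic etherification of the vinyl epoxide: both enantiomers pass through interconverting π-allyl complexes and boron-assisted delivery of the alcohol to the tertiary allyl terminus under ligand control should set the quaternary ether centre (the later C9).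

Step 5
Reactants: 8 (2R)-2-[(4-methoxybenzyl)oxy]-2-methylbut-3-en-1-ol
Product: 9 (2R)-2-[(4-methoxybenzyl)oxy]-2-methylbut-3-enal
Conditions: Dess–Martin periodinane, NaHCO3, CH2Cl2, 0 → 23 °C
Reagents that add atoms: none
Why: Dess–Martin oxidation of the primary alcohol to the aldehyde, whose quaternary α-carbon can neither epimerise nor move the alkene into conjugation.

Step 6
Reactants: 9 (2R)-2-[(4-methoxybenzyl)oxy]-2-methylbut-3-enal
Product: 11 (3S)-3-[(4-methoxybenzyl)oxy]-3-methylpent-4-enal, via methyl enol ether 10 (not isolated)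
Conditions: [Ph3PCH2OMe]Cl, KN(SiMe3)2, THF, −78 → 0 °C; then 1 M HCl (aq), THF, 0 °C
Reagents that add atoms: (methoxymethyl)triphenylphosphonium chloride, [Cl-].COC[P+](c1ccccc1)(c1ccccc1)c1ccccc1; water, O
Why: Wittig methoxymethylenation and acid hydrolysis of the enol ether give the one-carbon homologated aldehyde (C11), leaving the quaternary centre untouched.

Step 7
Reactants: 6 methyl (5R)-5-bromo-6,6-dimethyl-2-oxocyclohexane-1-carboxylate; 11 (3S)-3-[(4-methoxybenzyl)oxy]-3-methylpent-4-enal
Product: 13 (4R)-4-bromo-2-{(3S)-1-hydroxy-3-[(4-methoxybenzyl)oxy]-3-methylpent-4-en-1-yl}-3,3-dimethylcyclohexan-1-one (epimers at C6 and C11), via β-keto acid 12 (not isolated)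
Conditions: LiOH, THF/H2O, 0 °C, then 1 M HCl to pH 3 at 0 °C; then 11, MgBr2·OEt2, Et3N, THF, 0 → 23 °C
Reagents that add atoms: none
Why: Saponification to the β-keto acid and its magnesium-templated decarboxylative aldol addition to the aldehyde form the C6–C11 bond regiospecifically on the hindered side of the ketone; the two new centres (C6, C11) are left uncontrolled because steps 8 and 9 erase both.

Step 8
Reactants: 13 (4R)-4-bromo-2-{(3S)-1-hydroxy-3-[(4-methoxybenzyl)oxy]-3-methylpent-4-en-1-yl}-3,3-dimethylcyclohexan-1-one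
Product: 14 (4R)-4-bromo-2-{(3S)-3-[(4-methoxybenzyl)oxy]-3-methylpent-4-enoyl}-3,3-dimethylcyclohexan-1-one (enolised 1,3-diketone)
Conditions: Dess–Martin periodinane, NaHCO3, CH2Cl2, 0 → 23 °C
Reagents that add atoms: none
Why: Dess–Martin oxidation of the aldol to the enolised 1,3-diketone removes the C11 carbinol centre so that it can be set cleanly in step 10.

Step 9
Reactants: 14 (4R)-4-bromo-2-{(3S)-3-[(4-methoxybenzyl)oxy]-3-methylpent-4-enoyl}-3,3-dimethylcyclohexan-1-one
Product: 16 (2S,6R)-6-bromo-2-ethenyl-2,5,5-trimethyl-2,3,5,6,7,8-hexahydro-4H-chromen-4-one, via hydroxy diketone 15 (not isolated)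
Conditions: DDQ, CH2Cl2/pH 7 buffer, 0 °C; then TsOH·H2O (5 mol %), CH2Cl2, 23 °C
Reagents that add atoms: none
Why: DDQ cleaves the PMB ether oxidatively and the freed tertiary alcohol adds to the C5 carbonyl and dehydrates under mild acid (cyclodehydration of a δ-hydroxy 1,3-diketone) to the dihydropyranone, so the C5=C6 enol ether is formed at the robust vinylogous ester stage and C9 keeps its configuration.

Step 10
Reactants: 16 (2S,6R)-6-bromo-2-ethenyl-2,5,5-trimethyl-2,3,5,6,7,8-hexahydro-4H-chromen-4-one
Product: 17 (2S,4S,6R)-6-bromo-2-ethenyl-2,5,5-trimethyl-3,4,5,6,7,8-hexahydro-2H-chromen-4-ol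
Conditions: (R)-2-methyl-CBS-oxazaborolidine (0.5 equiv), catecholborane, PhMe, −78 → −40 °C; pH 7 work-up
Reagents that add atoms: none
Why: Corey–Bakshi–Shibata reduction attacks the carbonyl of the vinylogous ester in a 1,2 sense and, because the catalyst distinguishes the tetrasubstituted alkenyl flank from the CH2 flank while the remote C9 (methyl versus vinyl) exerts little bias, the (R)-oxazaborolidine should set C11 as S, cis to the vinyl group.

Step 11
Reactants: 17 (2S,4S,6R)-6-bromo-2-ethenyl-2,5,5-trimethyl-3,4,5,6,7,8-hexahydro-2H-chromen-4-ol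
Product: 18 tert-butyl{[(2S,4S,6R)-6-bromo-2-ethenyl-2,5,5-trimethyl-3,4,5,6,7,8-hexahydro-2H-chromen-4-yl]oxy}dimethylsilane
Conditions: TBSCl, imidazole, DMAP (cat.), DMF, 23 °C
Reagents that add atoms: tert-butyldimethylsilyl chloride, CC(C)(C)[Si](C)(C)Cl
Why: Silylation of the secondary allylic alcohol under basic conditions (silyl ether formation) avoids acid-promoted ionisation of the 4-oxygenated dihydropyran and installs a poor leaving group for the thermal step.

Step 12
Reactants: 18 tert-butyl{[(2S,4S,6R)-6-bromo-2-ethenyl-2,5,5-trimethyl-3,4,5,6,7,8-hexahydro-2H-chromen-4-yl]oxy}dimethylsilane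
Product: 19 (2R,6R,11S)-2-bromo-11-(tert-butyldimethylsilyloxy)-1,1,9-trimethylspiro[5.5]undec-8-en-5-one (target numbering)
Conditions: PhMe (degassed, 0.02 M), 2,6-di-tert-butyl-4-methylpyridine (0.1 equiv), sealed base-washed tube, 180 °C
Reagents that add atoms: none
Why: Heating should trigger a concerted, suprafacial [3,3]-sigmatropic (Claisen) shift of the allyl vinyl ether C7=C8–C9–O–C5=C6: the tertiary allylic C9–O bond breaks while C7 bonds to the enol-ether carbon C6, delivering the C5 ketone and the C8=C9 alkene. The closest known reaction type is the thermal ring-contracting Claisen rearrangement of 2-alkenyl-3,4-dihydro-2H-pyrans to cyclohex-3-enyl ketones. Ring B (C6–C7–C8=C9–C10–C11) is closed by this pericyclic C6–C7 bond formation through a boat-like transition state in which the vinyl group on the 2-position of the pyran reaches across to its 5-position, the only geometry the ring allows, so the six-membered oxacycle is exchanged for a six-membered carbocycle instead of being closed by an ionic exo or endo attack. The new quaternary centre C6 is set by chirality transfer from C9: the vinyl group can reach C6 only on the pyran face to which it is attached, which is also the face of the C11 silyloxy group (fixed in steps 4 and 10), so C7 enters cis to that oxygen and the 6R,11S relationship results while C9 becomes trigonal. The step needs periselectivity for the [3,3] path over retro-[4+2] loss of isoprene and over ionisation at the allylic C11–O or tertiary C9–O bonds; the irreversible formation of the C5 carbonyl, the weak tertiary allylic C9–O bond and the poorly leaving silyl ether, together with a non-polar, acid-free medium, should secure it.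

Step 13
Reactants: 19 (2R,6R,11S)-2-bromo-11-(tert-butyldimethylsilyloxy)-1,1,9-trimethylspiro[5.5]undec-8-en-5-one
Product: 20 (2R,6R,11S)-2-bromo-11-hydroxy-1,1,9-trimethylspiro[5.5]undec-8-en-5-one
Conditions: HF·pyridine, pyridine, THF, 0 → 23 °C
Reagents that add atoms: none
Why: Buffered HF cleaves the silyl ether (fluoride-mediated desilylation) without the basic conditions that could trigger retro-aldol cleavage of a β-hydroxy ketone with a quaternary α-carbon.

Step 14
Reactants: 20 (2R,6R,11S)-2-bromo-11-hydroxy-1,1,9-trimethylspiro[5.5]undec-8-en-5-one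
Product: 21 (2R,5R,6R,11S)-2-bromo-1,1,5,9-tetramethylspiro[5.5]undec-8-ene-5,11-diol
Conditions: MeMgBr (4 equiv), anhydrous CeCl3 (4 equiv), THF, −78 → 0 °C
Reagents that add atoms: methylmagnesium bromide, C[Mg]Br
Why: Organocerium-type 1,2-addition of the Grignard reagent to the hindered, enolisable ketone: the C11 alkoxide chelates the C5 carbonyl and thereby holds C11 in the carbonyl plane, the axial methyl of C1 then screens the face opposite to C7, and methyl should enter from the C7 side to give the 5R carbinol with its hydroxyl on the C11 side of ring A.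

Step 15
Reactants: 21 (2R,5R,6R,11S)-2-bromo-1,1,5,9-tetramethylspiro[5.5]undec-8-ene-5,11-diol
Product: 22 (2R,5R,6R,8S,9S,11S)-2,8-dibromo-5,9-epoxy-1,1,5,9-tetramethylspiro[5.5]undecan-11-ol (oxygen bridge from C5 to C9)
Conditions: NBS, CH2Cl2, −20 → 0 °C, dark
Reagents that add atoms: N-bromosuccinimide, O=C1CCC(=O)N1Br
Why: Bromoetherification: the C5 hydroxyl can trap only the bromonium ion on the opposite face of C8=C9 and attacks its tertiary carbon C9 (anti, Markovnikov addition, the mode by which α-terpineol closes to 2-bromo-1,8-cineole), so bromine is fixed at C8 trans to the new C9–O bond (8S, 9S).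

Step 16
Reactants: 22 (2R,5R,6R,8S,9S,11S)-2,8-dibromo-5,9-epoxy-1,1,5,9-tetramethylspiro[5.5]undecan-11-ol
Product: 23 (2R,5R,6R,8S,9S,11S)-2,8-dibromo-9-chloro-1,1,5,9-tetramethylspiro[5.5]undecane-5,11-diol
Conditions: HCl (2 M in Et2O, 2 equiv), Et4NCl (3 equiv), CH2Cl2, −40 → −10 °C; NaHCO3 quench
Reagents that add atoms: hydrogen chloride, Cl
Why: Acid-mediated opening of the cineole-type tertiary ether: the protonated oxygen is expelled from C9 by the antiperiplanar C8 bromine (the reverse of step 15) and chloride opens the bromonium ion at the tertiary carbon on the face the oxygen has left, so C9 keeps its configuration by double inversion and the C5–O bond remains as the tertiary alcohol.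

Compound list
1 | 3-methylbut-2-en-1-ol | CC(C)=CCO | starting material
2 | (2R)-2-bromo-3-chloro-3-methylbutan-1-ol | OC[C@@H](Br)C(C)(C)Cl | intermediate
3 | methyl acetoacetate (methyl 3-oxobutanoate) | COC(=O)CC(C)=O | starting material
4 | (2R)-2-bromo-3-chloro-3-methylbutyl trifluoromethanesulfonate | FC(F)(F)S(=O)(=O)OC[C@@H](Br)C(C)(C)Cl | intermediate
5 | methyl (6R)-6-bromo-7-chloro-7-methyl-3-oxooctanoate | COC(=O)CC(=O)CC[C@@H](Br)C(C)(C)Cl | intermediate
6 | methyl (5R)-5-bromo-6,6-dimethyl-2-oxocyclohexane-1-carboxylate (C1 epimers and enol) | COC(=O)C1C(=O)CC[C@@H](Br)C1(C)C | intermediate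
7 | 2-methyl-2-vinyloxirane (racemic) | CC1(C=C)CO1 | starting material
8 | (2R)-2-[(4-methoxybenzyl)oxy]-2-methylbut-3-en-1-ol | OC[C@](C)(OCc1ccc(OC)cc1)C=C | intermediate
9 | (2R)-2-[(4-methoxybenzyl)oxy]-2-methylbut-3-enal | O=C[C@](C)(OCc1ccc(OC)cc1)C=C | intermediate
10 | (3R)-1-methoxy-3-[(4-methoxybenzyl)oxy]-3-methylpenta-1,4-diene (E/Z mixture) | COC=C[C@](C)(OCc1ccc(OC)cc1)C=C | intermediate
11 | (3S)-3-[(4-methoxybenzyl)oxy]-3-methylpent-4-enal | O=CC[C@](C)(OCc1ccc(OC)cc1)C=C | intermediate
12 | (5R)-5-bromo-6,6-dimethyl-2-oxocyclohexane-1-carboxylic acid | OC(=O)C1C(=O)CC[C@@H](Br)C1(C)C | intermediate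
13 | (4R)-4-bromo-2-{(3S)-1-hydroxy-3-[(4-methoxybenzyl)oxy]-3-methylpent-4-en-1-yl}-3,3-dimethylcyclohexan-1-one (mixture of epimers at ring C2 and at the carbinol carbon) | O=C1CC[C@@H](Br)C(C)(C)C1C(O)C[C@](C)(OCc1ccc(OC)cc1)C=C | intermediate
14 | (4R)-4-bromo-2-{(3S)-3-[(4-methoxybenzyl)oxy]-3-methylpent-4-enoyl}-3,3-dimethylcyclohexan-1-one (enolised) | O=C1CC[C@@H](Br)C(C)(C)C1C(=O)C[C@](C)(OCc1ccc(OC)cc1)C=C | intermediate
15 | (4R)-4-bromo-2-[(3S)-3-hydroxy-3-methylpent-4-enoyl]-3,3-dimethylcyclohexan-1-one | O=C1CC[C@@H](Br)C(C)(C)C1C(=O)C[C@](C)(O)C=C | intermediate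
16 | (2S,6R)-6-bromo-2-ethenyl-2,5,5-trimethyl-2,3,5,6,7,8-hexahydro-4H-chromen-4-one | CC1(C)[C@H](Br)CCC2=C1C(=O)C[C@@](C)(C=C)O2 | intermediate
17 | (2S,4S,6R)-6-bromo-2-ethenyl-2,5,5-trimethyl-3,4,5,6,7,8-hexahydro-2H-chromen-4-ol | CC1(C)[C@H](Br)CCC2=C1[C@@H](O)C[C@@](C)(C=C)O2 | intermediate
18 | tert-butyl{[(2S,4S,6R)-6-bromo-2-ethenyl-2,5,5-trimethyl-3,4,5,6,7,8-hexahydro-2H-chromen-4-yl]oxy}dimethylsilane | CC1(C)[C@H](Br)CCC2=C1[C@@H](O[Si](C)(C)C(C)(C)C)C[C@@](C)(C=C)O2 | intermediate
19 | (2R,6R,11S)-2-bromo-11-(tert-butyldimethylsilyloxy)-1,1,9-trimethylspiro[5.5]undec-8-en-5-one | CC1(C)[C@H](Br)CCC(=O)[C@]12CC=C(C)C[C@@H]2O[Si](C)(C)C(C)(C)C | intermediate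
20 | (2R,6R,11S)-2-bromo-11-hydroxy-1,1,9-trimethylspiro[5.5]undec-8-en-5-one | CC1(C)[C@H](Br)CCC(=O)[C@]12CC=C(C)C[C@@H]2O | intermediate
21 | (2R,5R,6R,11S)-2-bromo-1,1,5,9-tetramethylspiro[5.5]undec-8-ene-5,11-diol | CC1(C)[C@H](Br)CC[C@@](C)(O)[C@]12CC=C(C)C[C@@H]2O | intermediate
22 | (2R,5R,6R,8S,9S,11S)-2,8-dibromo-5,9-epoxy-1,1,5,9-tetramethylspiro[5.5]undecan-11-ol | CC1(C)[C@H](Br)CC[C@@](C)(O3)[C@]12C[C@H](Br)[C@]3(C)C[C@@H]2O | intermediate
23 | (2R,5R,6R,8S,9S,11S)-2,8-dibromo-9-chloro-1,1,5,9-tetramethylspiro[5.5]undecane-5,11-diol | CC1(C)[C@H](Br)CC[C@@](C)(O)[C@]12C[C@H](Br)[C@@](C)(Cl)C[C@@H]2O | target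

Total step count: 16.
Longest linear sequence: 13 steps (steps 1–3 or steps 4–6, then steps 7–16).

Steps most likely to fail

Step 12. At the temperature that the boat transition state demands, ionisation or elimination at the allylic silyloxy position, or cycloreversion to isoprene and a ring A enone, may outrun the sigmatropic shift. The fallback sets out from 16 and moves the rearrangement to the vinylogous ester, an O-allyl enol ether of a 1,3-diketone that has no leaving group at C11. Heating 16 (PhMe, sealed tube, about 170 °C) should give the spiro diketone F1 with C6 set in the same way. LiBH(sBu)3 (THF, −78 °C) should then reduce the less hindered ring B carbonyl from the face opposite to the C1 gem-dimethyl group, which returns to the route at 20.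

Step 14. Methyl may add to the wrong face if ring A reacts from its other chair, and the β-alkoxide may instead undergo deprotonation or retro-aldol cleavage. The fallback sets out from 19 and replaces chelation control by steric control on the silyl ether. MeLi/CeCl3 (THF, −78 °C) is added to 19, where the bulky silyloxy group shields the C11 side and no alkoxide can fragment, to give the silyl-protected tertiary alcohol F2. HF·pyridine then returns to the route at 21.

Step 16. The other tertiary C–O bond (at C5), in the ether or in the product, may ionise in competition with the bromine-assisted ionisation at C9, with elimination, fragmentation of the 1,3-diol or chloride at C5 as the result. The fallback sets out from 19 and runs the tether chemistry with a secondary C5 oxygen, adding the methyl group last. iBu2AlH (CH2Cl2, −78 °C) should give the C5 secondary alcohol F3 (hydroxyl on the C11 side; the epimer can be re-oxidised). NBS closes the bridged secondary bromo ether F4. HCl/Et4NCl, which now can ionise only the tertiary C9–O bond, gives the bromo chloro alcohol F5. Dess–Martin oxidation gives the bromo chloro ketone F6, HF·pyridine the hydroxy ketone F7, and MeMgBr/CeCl3 as in step 14 returns to the route at 23.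

Further compounds
F1 | step 12 | (2R)-2-bromo-1,1,9-trimethylspiro[5.5]undec-8-ene-5,11-dione, C6 configured as in 19 | CC1(C)[C@H](Br)CCC(=O)[C@]12CC=C(C)CC2=O
F2 | step 14 | 11-O-tert-butyldimethylsilyl ether of diol 21 (2-bromo-11-silyloxy-1,1,5,9-tetramethylspiro[5.5]undec-8-en-5-ol, centres as in 21) | CC1(C)[C@H](Br)CC[C@@](C)(O)[C@]12CC=C(C)C[C@@H]2O[Si](C)(C)C(C)(C)C
F3 | step 16 | 2-bromo-11-(tert-butyldimethylsilyloxy)-1,1,9-trimethylspiro[5.5]undec-8-en-5-ol, C5 hydroxyl on the C11 side, other centres as in 19 | CC1(C)[C@H](Br)CC[C@@H](O)[C@]12CC=C(C)C[C@@H]2O[Si](C)(C)C(C)(C)C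
F4 | step 16 | 2,8-dibromo-5,9-epoxy-11-(tert-butyldimethylsilyloxy)-1,1,9-trimethylspiro[5.5]undecane, C8 bromine trans to the oxygen bridge | CC1(C)[C@H](Br)CC[C@@H](O3)[C@]12C[C@H](Br)[C@]3(C)C[C@@H]2O[Si](C)(C)C(C)(C)C
F5 | step 16 | 2,8-dibromo-9-chloro-11-(tert-butyldimethylsilyloxy)-1,1,9-trimethylspiro[5.5]undecan-5-ol, C8 and C9 as in 23 | CC1(C)[C@H](Br)CC[C@@H](O)[C@]12C[C@H](Br)[C@@](C)(Cl)C[C@@H]2O[Si](C)(C)C(C)(C)C
F6 | step 16 | 2,8-dibromo-9-chloro-11-(tert-butyldimethylsilyloxy)-1,1,9-trimethylspiro[5.5]undecan-5-one | CC1(C)[C@H](Br)CCC(=O)[C@]12C[C@H](Br)[C@@](C)(Cl)C[C@@H]2O[Si](C)(C)C(C)(C)C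
F7 | step 16 | 2,8-dibromo-9-chloro-11-hydroxy-1,1,9-trimethylspiro[5.5]undecan-5-one | CC1(C)[C@H](Br)CCC(=O)[C@]12C[C@H](Br)[C@@](C)(Cl)C[C@@H]2O
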